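**Retrosynthetic overview**

- 11 ⇐ 10 by desilylation of the ring C phenol; 10 ⇐ 8 by Julia–Kocienski ethylidenation of the C5 aldehyde. The propenyl group is held back as CHO so that only one alkene meets palladium.
- Feature: in benzofuran numbering (O1, C2, C3; ring A benzo, ring B dihydrofuran, ring C pendant aryl with ipso carbon C1'), C2 bears both O1 and C1' while C3 bears only H and CH3. C2 is thus the doubly functionalised CH2 terminus, and C3 the internal carbon, of a ring A 2-isopropenylphenol.
- Key disconnection: O1–C2 and C2–C1' in one operation, 8 ⇐ phenol 3 + boronic acid 7, by enantioselective palladium-catalysed 1,1-oxyarylation. Ring B is the only ring formed; rings A and C are bought.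
- 3 ⇐ 5-bromovanillin 1 + isopropenyl boronate 2 (Suzuki). 7 ⇐ 2,3-dimethoxyphenol 4 by silylation, sterically directed Ir-catalysed C–H borylation at C5, and pinacol cleavage.

Key step: step 5

Assumption: 5-(ethylsulfonyl)-1-phenyl-1H-tetrazole (9) is taken as a purchasable Julia–Kocienski reagent.

Remark: which antipode of the pyridine-oxazoline ligand gives the Si-face insertion needed for (3S) cannot be predicted with confidence. Whichever one delivers the (2S,3S) series is used, as settled by the first experiment.

**Route**

Step 1
Reactants: 1 5-bromovanillin (3-bromo-4-hydroxy-5-methoxybenzaldehyde); 2 isopropenylboronic acid pinacol ester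
Product: 3 4-hydroxy-3-methoxy-5-(prop-1-en-2-yl)benzaldehyde
Conditions: PdCl2(dppf) (5 mol%), K2CO3 (3 equiv), 1,4-dioxane/H2O 4:1, 90 °C; then aq. NH4Cl
Reagents that add atoms: none
Why: Suzuki–Miyaura coupling of an aryl bromide with an alkenylboronic ester; the free phenol is tolerated in aqueous carbonate, and the para-formyl group keeps the phenoxide ring electron-poor enough for oxidative addition.

Step 2
Reactants: 4 2,3-dimethoxyphenol
Product: 5 tert-butyl(2,3-dimethoxyphenoxy)dimethylsilane
Conditions: TBSCl (1.2 equiv), imidazole (2 equiv), DMF, rt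
Reagents that add atoms: tert-butyldimethylsilyl chloride (TBSCl), CC(C)(C)[Si](C)(C)Cl
Why: standard imidazole-promoted silylation of a phenol, giving a protecting group that survives the borylation, the periodate cleavage, the oxidative palladium step and the olefination.

Step 3
Reactants: 5 tert-butyl(2,3-dimethoxyphenoxy)dimethylsilane
Product: 6 2-[3-(tert-butyldimethylsilyloxy)-4,5-dimethoxyphenyl]-4,4,5,5-tetramethyl-1,3,2-dioxaborolane
Conditions: [Ir(cod)(OMe)]2 (1.5 mol%), 4,4'-di-tert-butyl-2,2'-bipyridine (3 mol%), B2pin2 (1.0 equiv), THF, 80 °C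
Reagents that add atoms: bis(pinacolato)diboron (B2pin2), CC1(C)OB(OC1(C)C)B1OC(C)(C)C(C)(C)O1
Why: iridium-catalysed aromatic C–H borylation is governed by sterics, and in the 1,2,3-trisubstituted arene 5 only C5 has no ortho substituent, so boron should enter there, meta to the silyloxy group and para to the central methoxy group.

Step 4
Reactants: 6 2-[3-(tert-butyldimethylsilyloxy)-4,5-dimethoxyphenyl]-4,4,5,5-tetramethyl-1,3,2-dioxaborolane
Product: 7 [3-(tert-butyldimethylsilyloxy)-4,5-dimethoxyphenyl]boronic acid
Conditions: NaIO4 (3 equiv), NH4OAc (3 equiv), acetone/H2O 1:1, rt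
Reagents that add atoms: water, O
Why: oxidative cleavage of a pinacol boronate, in which hydrolysis is driven by periodate cleavage of the released pinacol to acetone; the buffered, near-neutral medium should spare the aryl silyl ether, and no free phenol is present for periodate to oxidise.

Step 5
Reactants: 3 4-hydroxy-3-methoxy-5-(prop-1-en-2-yl)benzaldehyde; 7 [3-(tert-butyldimethylsilyloxy)-4,5-dimethoxyphenyl]boronic acid (2 equiv)
Product: 8 (2S,3S)-2-[3-(tert-butyldimethylsilyloxy)-4,5-dimethoxyphenyl]-7-methoxy-3-methyl-2,3-dihydro-1-benzofuran-5-carbaldehyde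
Conditions: Pd(MeCN)2(OTs)2 (8 mol%), 4-tert-butyl-2-[5-(trifluoromethyl)pyridin-2-yl]-4,5-dihydrooxazole (10 mol%, the enantiomer that gives 2S,3S), 3 Å MS, O2 (1 atm), DMF, rt
Reagents that add atoms: none
Why: Proposed new method: transmetalation of 7 to the cationic divalent palladium–pyridine-oxazoline complex gives an aryl–palladium that adds syn across the isopropenyl group of 3, ring C going to the terminal carbon (C2) and palladium to the internal carbon (C3); beta-hydride elimination towards C2 gives the bound (E)-alpha-methylstilbene, reinsertion on the same face puts hydrogen on C3 and palladium on C2 as a pi-benzyl species stabilised by ring C, and the phenoxide, held on palladium in a six-membered oxapalladacycle (Pd, C2, C3, C3a, C7a, O1), forms O1–C2 by reductive elimination, after which O2 reoxidises zerovalent palladium. The closest known reaction types are the palladium-catalysed 1,1-diarylation and 1,1-arylacetoxylation of terminal alkenes and the enantioselective redox-relay oxidative Heck arylation with arylboronic acids under this catalyst, where the chain walk ends at an alcohol and not in C–O bond formation. Ring B closes by C(sp3)–O reductive elimination, the six-membered palladacycle contracting to the five-membered ring O1, C2, C3, C3a, C7a. C3 is set by the chiral ligand, which must direct insertion to the Si face of the internal alkene carbon, and this face is kept as long as the palladium hydride stays on the alkene; C2 is set relative to C3 by syn hydropalladation of the E-alkene followed by C–O formation with retention, which places ring C trans to the methyl group. The step needs aryl delivery to the terminal carbon (secured by the 1,1-disubstitution of the alkene), chain walk and C–O closure in preference to release of the Heck stilbene (secured by the ortho phenoxide, which holds palladium, and by pi-benzyl stabilisation from ring C), and no ortho-quinone methide formation or phenol oxidation (secured by the para-formyl group, which makes ring A electron-poor). The excess of 7 also consumes peroxide formed from O2.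

Step 6
Reactants: 8 (2S,3S)-2-[3-(tert-butyldimethylsilyloxy)-4,5-dimethoxyphenyl]-7-methoxy-3-methyl-2,3-dihydro-1-benzofuran-5-carbaldehyde; 9 5-(ethylsulfonyl)-1-phenyl-1H-tetrazole
Product: 10 tert-butyl{5-[(2S,3S)-7-methoxy-3-methyl-5-[(E)-prop-1-en-1-yl]-2,3-dihydro-1-benzofuran-2-yl]-2,3-dimethoxyphenoxy}dimethylsilane
Conditions: 9 (1.5 equiv), KN(SiMe3)2 (1.4 equiv), DME, −60 °C; then 8, −60 °C to rt
Reagents that add atoms: none
Why: Julia–Kocienski olefination, in which the metalated phenyltetrazolyl sulfone adds to the aromatic aldehyde and Smiles rearrangement with loss of SO2 and tetrazololate should give the E-alkene preferentially with potassium counter-ion in DME; the base is consumed by the sulfone before 8 is added, so C2 and C3 are not touched.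

Step 7
Reactants: 10 tert-butyl{5-[(2S,3S)-7-methoxy-3-methyl-5-[(E)-prop-1-en-1-yl]-2,3-dihydro-1-benzofuran-2-yl]-2,3-dimethoxyphenoxy}dimethylsilane
Product: 11 5-[(2S,3S)-7-methoxy-3-methyl-5-[(E)-prop-1-en-1-yl]-2,3-dihydro-1-benzofuran-2-yl]-2,3-dimethoxyphenol (target)
Conditions: Bu4NF (1.1 equiv), AcOH (1.1 equiv), THF, 0 °C
Reagents that add atoms: none
Why: fluoride-mediated cleavage of an aryl silyl ether, fast because phenoxide leaves silicon readily; acetic acid buffers the phenoxide, and neither the propenyl group nor the stereocentres are affected.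

**Compound list**

1 | 5-bromovanillin (3-bromo-4-hydroxy-5-methoxybenzaldehyde) | O=Cc1cc(Br)c(O)c(OC)c1 | starting material
2 | isopropenylboronic acid pinacol ester | CC(=C)B1OC(C)(C)C(C)(C)O1 | starting material
3 | 4-hydroxy-3-methoxy-5-(prop-1-en-2-yl)benzaldehyde | CC(=C)c1cc(C=O)cc(OC)c1O | intermediate
4 | 2,3-dimethoxyphenol | COc1cccc(O)c1OC | starting material
5 | tert-butyl(2,3-dimethoxyphenoxy)dimethylsilane | COc1cccc(O[Si](C)(C)C(C)(C)C)c1OC | intermediate
6 | 2-[3-(tert-butyldimethylsilyloxy)-4,5-dimethoxyphenyl]-4,4,5,5-tetramethyl-1,3,2-dioxaborolane | COc1cc(B2OC(C)(C)C(C)(C)O2)cc(O[Si](C)(C)C(C)(C)C)c1OC | intermediate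
7 | [3-(tert-butyldimethylsilyloxy)-4,5-dimethoxyphenyl]boronic acid | OB(O)c1cc(O[Si](C)(C)C(C)(C)C)c(OC)c(OC)c1 | intermediate
8 | (2S,3S)-2-[3-(tert-butyldimethylsilyloxy)-4,5-dimethoxyphenyl]-7-methoxy-3-methyl-2,3-dihydro-1-benzofuran-5-carbaldehyde | O=Cc1cc(OC)c2c(c1)[C@H](C)[C@@H](c1cc(O[Si](C)(C)C(C)(C)C)c(OC)c(OC)c1)O2 | intermediate
9 | 5-(ethylsulfonyl)-1-phenyl-1H-tetrazole | CCS(=O)(=O)c1nnnn1-c1ccccc1 | starting material
10 | tert-butyl{5-[(2S,3S)-7-methoxy-3-methyl-5-[(E)-prop-1-en-1-yl]-2,3-dihydro-1-benzofuran-2-yl]-2,3-dimethoxyphenoxy}dimethylsilane | C/C=C/c1cc(OC)c2c(c1)[C@H](C)[C@@H](c1cc(O[Si](C)(C)C(C)(C)C)c(OC)c(OC)c1)O2 | intermediate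
11 | 5-[(2S,3S)-7-methoxy-3-methyl-5-[(E)-prop-1-en-1-yl]-2,3-dihydro-1-benzofuran-2-yl]-2,3-dimethoxyphenol | C/C=C/c1cc(OC)c2c(c1)[C@H](C)[C@@H](c1cc(O)c(OC)c(OC)c1)O2 | target

**Step count**

Total: 7 steps. Longest linear sequence: 6 steps (4 → 5 → 6 → 7 → 8 → 10 → 11; steps 2, 3, 4, 5, 6, 7).

**Steps most likely to fail**

Step 5 (labelled as a proposed new method). Three things may go wrong:
- the alkene may leave the palladium hydride before reinsertion, so that the Heck stilbene is released;
- partial dissociation and re-coordination may erode the enantioselectivity;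
- backside C–O closure by unbound phenol would give the cis isomer.

The fallback sets out from 3 and 7 and comes back at 8, separating the two bond formations with known reactions. A base-free oxidative Heck coupling under an achiral catalyst (Pd(OAc)2, 2,9-dimethyl-1,10-phenanthroline, O2, DMF) should give the stilbene 4-hydroxy-3-methoxy-5-{(E)-1-[3-(tert-butyldimethylsilyloxy)-4,5-dimethoxyphenyl]prop-1-en-2-yl}benzaldehyde F1. Any 1,1-disubstituted alkene isomer formed with it converges on the same cation in the next operation. Acid-catalysed intramolecular hydroalkoxylation (catalytic TfOH, CH2Cl2, 0 °C) should protonate C3 and generate the C2 benzylic cation stabilised by ring C. The phenol should then close ring B anti to the methyl group, giving 8 as the racemate with its mirror image, the (2R,3R)-aldehyde F2. Preparative chromatography on a polysaccharide chiral stationary phase then gives 8 as the single enantiomer, at the cost of half the material.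

Step 6. The elimination of the Julia–Kocienski adduct may not be E-selective enough, leaving Z-propenyl isomer that is hard to separate. The fallback sets out from 8 and comes back at 10 by a Takai–Utimoto ethylidenation (CrCl2, CH3CHI2, THF, rt). This runs through a geminal dichromium reagent and is E-selective for a different reason; no compound outside the list is formed (F0).

Step 4. Cleavage of the pinacol ester may stop short, or the silyl ether or the C–B bond may be lost on prolonged exposure to the aqueous oxidant. The fallback sets out from 6 and comes back at 7. Transesterification with diethanolamine (Et2O, rt) should precipitate the diethanolamine boronate 2-[3-(tert-butyldimethylsilyloxy)-4,5-dimethoxyphenyl]-1,3,6,2-dioxazaborocane F3. This is filtered off and hydrolysed by brief shaking with 0.1 M aqueous HCl and Et2O to give 7, without any oxidant.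

**Further compounds**

F1 | step 5 | 4-hydroxy-3-methoxy-5-{(E)-1-[3-(tert-butyldimethylsilyloxy)-4,5-dimethoxyphenyl]prop-1-en-2-yl}benzaldehyde | C/C(=C\c1cc(O[Si](C)(C)C(C)(C)C)c(OC)c(OC)c1)c1cc(C=O)cc(OC)c1O
F2 | step 5 | (2R,3R)-2-[3-(tert-butyldimethylsilyloxy)-4,5-dimethoxyphenyl]-7-methoxy-3-methyl-2,3-dihydro-1-benzofuran-5-carbaldehyde (enantiomer of 8, formed with 8 as the racemate) | O=Cc1cc(OC)c2c(c1)[C@@H](C)[C@H](c1cc(O[Si](C)(C)C(C)(C)C)c(OC)c(OC)c1)O2
F0 | step 6 | none | none
F3 | step 4 | 2-[3-(tert-butyldimethylsilyloxy)-4,5-dimethoxyphenyl]-1,3,6,2-dioxazaborocane | COc1cc(B2OCCNCCO2)cc(O[Si](C)(C)C(C)(C)C)c1OC
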